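**Overview**
1. Retrosynthetic cuts: the three phenol protecting groups come off last and the diarylmethane CH2 is traced back to a carbinol. The central ring then loses two neighbouring C–C bonds together, C4–CH(OH)Ar (the 4-hydroxybenzyl carbon) and C3–CH2 (the phenethyl chain).
2. Enabling feature: in the central phenol ring C5 (OMe), C4 (benzyl carbon) and C3 (phenethyl carbon) are contiguous. C3/C4 therefore map onto the triple bond of a 3-methoxybenzyne, whose neighbouring OMe sends a carbon nucleophile to C3 and leaves the metal on C4.
3. Forward order: no ring is built. Three purchased benzene rings are joined in one flask around the central ring, first the phenethyl chain (as its Grignard reagent) at the former C–F carbon, then the benzylic carbon (from 4-benzyloxybenzaldehyde) at the carbon next to OMe.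
4. The two resorcinol oxygens are distinguished from the start (OMe versus OTIPS). Ionic deoxygenation, desilylation and hydrogenolysis finish the synthesis.
5. Stereochemistry: the target is achiral. The only stereocentre of the route, the carbinol carbon, arises racemic and is erased by the deoxygenation.

Key step: step 5

Remark: the target SMILES contains no stereocentre, so the request for a single enantiomer is met by the achiral compound itself and no enantiocontrol is built in.

**Step 1**
Reactants: 1 3-fluoro-5-methoxyphenol
Product: 2 (3-fluoro-5-methoxyphenoxy)triisopropylsilane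
Conditions: TIPSCl, imidazole, DMF, 0 °C → rt
Reagents that add atoms: triisopropylsilyl chloride, CC(C)[Si](Cl)(C(C)C)C(C)C
Why: Imidazole-promoted silylation of a phenol is routine, and the bulky TIPS ether tolerates s-BuLi and Grignard reagents, directs metalation poorly and screens both C–H bonds beside it.

**Step 2**
Reactants: 3 2-(2-hydroxyphenyl)ethanol
Product: 4 2-[2-(benzyloxy)phenyl]ethanol
Conditions: BnBr, K2CO3, acetone, reflux
Reagents that add atoms: benzyl bromide, BrCc1ccccc1
Why: In this Williamson ether synthesis carbonate deprotonates only the far more acidic phenol, so benzylation should be selective for the aryl oxygen, and masking the phenol also rules out later closure to 2,3-dihydrobenzofuran.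

**Step 3**
Reactants: 4 2-[2-(benzyloxy)phenyl]ethanol
Product: 5 1-(benzyloxy)-2-(2-bromoethyl)benzene
Conditions: CBr4, PPh3, CH2Cl2, 0 °C
Reagents that add atoms: carbon tetrabromide, BrC(Br)(Br)Br
Why: The Appel reaction displaces the oxyphosphonium salt of an unhindered primary alcohol by bromide (SN2) under neutral conditions that leave the benzyl ether untouched.

**Step 4**
Reactants: 5 1-(benzyloxy)-2-(2-bromoethyl)benzene
Product: 6 [2-(2-benzyloxyphenyl)ethyl]magnesium bromide
Conditions: Mg turnings (excess, I2 crystal), THF, slow addition of dilute 5, rt → 40 °C; titrated and used as THF solution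
Reagents that add atoms: magnesium, [Mg]
Why: Grignard formation by direct magnesium insertion into a primary alkyl bromide is standard, slow addition to excess activated metal keeps Wurtz coupling low, and the aryl benzyl ether is inert to the reagent.

**Step 5**
Reactants: 2 (3-fluoro-5-methoxyphenoxy)triisopropylsilane; 6 [2-(2-benzyloxyphenyl)ethyl]magnesium bromide; 7 4-(benzyloxy)benzaldehyde
Product: 11 racemic [4-(benzyloxy)phenyl]{2-[2-(2-benzyloxyphenyl)ethyl]-6-methoxy-4-(triisopropylsilyloxy)phenyl}methanol, via aryllithium 8 (not isolated), via aryne 9 (not isolated), via arylmagnesium bromide 10 (not isolated)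
Conditions: 2, s-BuLi (1.0 equiv), THF, −78 °C; then 6 (ca. 2.5 equiv), −78 °C → rt; then 7 (ca. 3 equiv), 0 °C → rt; aq NH4Cl
Reagents that add atoms: none
Why: Directed ortho-lithiation removes the ring proton between F and OMe of 2, which is acidified by both groups and reached through Li–OMe coordination while the TIPS group screens the other two C–H bonds, and the resulting 8 holds at −78 °C. On warming with 6 present, metal fluoride is lost to give aryne 9, the alkyl–Mg bond adds across the strained triple bond (carbomagnesiation) to form the ring–CH2 bond at the former C–F carbon, and the new aryl Grignard 10 undergoes 1,2-addition to the non-enolisable aldehyde 7 to form the ring–CH(OH) bond. The closest known reaction type is the three-component coupling of 3-alkoxybenzynes, generated from lithiated fluoroanisoles, with Grignard reagents and carbonyl electrophiles. The regioselectivity needed is secured by the σ-withdrawing OMe next to the triple bond, which distorts and polarises the aryne so that the nucleophile attacks the distal carbon and the metal ends on the proximal carbon, where the methoxy oxygen can chelate it; the remote silyloxy group should have little say. Chemoselectivity rests on stoichiometry: one equivalent of s-BuLi leaves no free alkyllithium, the surplus of 6 outcompetes 8 for the aryne, and extra 7 turns leftover 6 into a separable alcohol. No ring closes, and the one new stereocentre (the carbinol carbon) forms without control as a racemate and is deleted in step 6.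

**Step 6**
Reactants: 11 racemic [4-(benzyloxy)phenyl]{2-[2-(2-benzyloxyphenyl)ethyl]-6-methoxy-4-(triisopropylsilyloxy)phenyl}methanol
Product: 12 {3-[2-(2-benzyloxyphenyl)ethyl]-4-(4-benzyloxybenzyl)-5-methoxyphenoxy}triisopropylsilane
Conditions: Et3SiH (excess, premixed with 11), TFA added dropwise, CH2Cl2, 0 °C
Reagents that add atoms: none
Why: In this ionic hydrogenation TFA ionises the doubly benzylic alcohol to a cation stabilised by the para-benzyloxy, ortho-methoxy and para-silyloxy groups, and the silane already present should deliver hydride faster than the only intramolecular trap (a seven-membered Friedel–Crafts closure onto a position meta to OBn and thus unactivated), while TIPS and benzyl ethers tolerate brief cold TFA.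

**Step 7**
Reactants: 12 {3-[2-(2-benzyloxyphenyl)ethyl]-4-(4-benzyloxybenzyl)-5-methoxyphenoxy}triisopropylsilane
Product: 13 3-[2-(2-benzyloxyphenyl)ethyl]-4-(4-benzyloxybenzyl)-5-methoxyphenol
Conditions: TBAF, AcOH (1:1), THF, 0 °C
Reagents that add atoms: none
Why: Fluoride-induced cleavage of an aryl silyl ether is driven by Si–F bond formation, the acetic acid buffer protonates the phenoxide as it forms, and benzyl and methyl ethers are inert.

**Step 8**
Reactants: 13 3-[2-(2-benzyloxyphenyl)ethyl]-4-(4-benzyloxybenzyl)-5-methoxyphenol
Product: 14 3-[2-(2-hydroxyphenyl)ethyl]-4-[(4-hydroxyphenyl)methyl]-5-methoxyphenol (target)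
Conditions: H2 (1 atm), 10% Pd/C, EtOAc–MeOH, rt
Reagents that add atoms: none
Why: Catalytic hydrogenolysis cleaves both aryl benzyl ethers, while the methyl ether, the diarylmethane and bibenzyl C–C bonds and the arene rings are untouched at ambient pressure and temperature.

**Compound list**
1 | 3-fluoro-5-methoxyphenol | COc1cc(O)cc(F)c1 | starting material
2 | (3-fluoro-5-methoxyphenoxy)triisopropylsilane | COc1cc(O[Si](C(C)C)(C(C)C)C(C)C)cc(F)c1 | intermediate
3 | 2-(2-hydroxyphenyl)ethanol | OCCc1ccccc1O | starting material
4 | 2-[2-(benzyloxy)phenyl]ethanol | OCCc1ccccc1OCc1ccccc1 | intermediate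
5 | 1-(benzyloxy)-2-(2-bromoethyl)benzene | BrCCc1ccccc1OCc1ccccc1 | intermediate
6 | [2-(2-benzyloxyphenyl)ethyl]magnesium bromide | Br[Mg]CCc1ccccc1OCc1ccccc1 | intermediate
7 | 4-(benzyloxy)benzaldehyde | O=Cc1ccc(OCc2ccccc2)cc1 | starting material
8 | [2-fluoro-6-methoxy-4-(triisopropylsilyloxy)phenyl]lithium | COc1cc(O[Si](C(C)C)(C(C)C)C(C)C)cc(F)c1[Li] | intermediate
9 | 3-methoxy-5-(triisopropylsilyloxy)benzyne | COC1=CC(O[Si](C(C)C)(C(C)C)C(C)C)=CC#C1 | intermediate
10 | {2-[2-(2-benzyloxyphenyl)ethyl]-6-methoxy-4-(triisopropylsilyloxy)phenyl}magnesium bromide | COc1cc(O[Si](C(C)C)(C(C)C)C(C)C)cc(CCc2ccccc2OCc2ccccc2)c1[Mg]Br | intermediate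
11 | racemic [4-(benzyloxy)phenyl]{2-[2-(2-benzyloxyphenyl)ethyl]-6-methoxy-4-(triisopropylsilyloxy)phenyl}methanol | COc1cc(O[Si](C(C)C)(C(C)C)C(C)C)cc(CCc2ccccc2OCc2ccccc2)c1C(O)c1ccc(OCc2ccccc2)cc1 | intermediate
12 | {3-[2-(2-benzyloxyphenyl)ethyl]-4-(4-benzyloxybenzyl)-5-methoxyphenoxy}triisopropylsilane | COc1cc(O[Si](C(C)C)(C(C)C)C(C)C)cc(CCc2ccccc2OCc2ccccc2)c1Cc1ccc(OCc2ccccc2)cc1 | intermediate
13 | 3-[2-(2-benzyloxyphenyl)ethyl]-4-(4-benzyloxybenzyl)-5-methoxyphenol | COc1cc(O)cc(CCc2ccccc2OCc2ccccc2)c1Cc1ccc(OCc2ccccc2)cc1 | intermediate
14 | 3-[2-(2-hydroxyphenyl)ethyl]-4-[(4-hydroxyphenyl)methyl]-5-methoxyphenol | COc1cc(O)cc(CCc2ccccc2O)c1Cc1ccc(O)cc1 | target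

**Step count and risks**
Total steps: 8.
Longest linear sequence: 7 (3 → 4 → 5 → 6 → 11 → 12 → 13 → 14).

**Step 5.** Several processes could erode the coupling:
- The aryne may be consumed by its own metalated precursor.
- The aryne may be reduced by β-hydride transfer from the phenethyl Grignard reagent.
- Part of the lithiation may occur beside fluorine on the silyloxy side.
- The crowded aryl Grignard may add sluggishly to the aldehyde.

The fallback gives up the aryne, sets out from aldehyde 7 and bromide 5, and comes back at 12. Purchased 3-bromo-5-methoxyphenol would be silylated (TIPSCl, imidazole) to (3-bromo-5-methoxyphenoxy)triisopropylsilane F1. LDA in THF at −78 °C should deprotonate between Br and OMe without bromine–lithium exchange, giving [2-bromo-6-methoxy-4-(triisopropylsilyloxy)phenyl]lithium F2. This is added at once to 7 to give [4-(benzyloxy)phenyl][2-bromo-6-methoxy-4-(triisopropylsilyloxy)phenyl]methanol F3. Et3SiH/TFA would reduce it to {4-[4-(benzyloxy)benzyl]-3-bromo-5-methoxyphenoxy}triisopropylsilane F4. Zinc insertion into 5 (Zn dust, LiCl, THF) gives [2-(2-benzyloxyphenyl)ethyl]zinc bromide F5. A Negishi coupling of the aryl bromide with this alkylzinc reagent (Pd(OAc)2, SPhos, THF) then forms the ring–CH2 bond and delivers 12.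

**Step 4.** Wurtz homocoupling and base-induced loss of HBr to the styrene during the insertion could leave a weak, impure reagent solution, which matters because the reagent is used in excess. The fallback sets out from alcohol 4 and comes back at 6. An Appel-type iodination (I2, PPh3, imidazole, CH2Cl2) gives 1-(benzyloxy)-2-(2-iodoethyl)benzene F6. Iodine–lithium exchange with t-BuLi (2 equiv, Et2O–pentane, −78 °C) gives [2-(2-benzyloxyphenyl)ethyl]lithium F7. Transmetalation with MgBr2·OEt2 at −78 °C then supplies 6 without contact between alkyl halide and magnesium metal.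

**Step 6.** The diarylmethyl cation may be captured by an arene instead of hydride, either through seven-membered Friedel–Crafts closure or through intermolecular alkylation of an electron-rich ring. The acid may also strip the silyl ether. The fallback avoids a free cation, sets out from 11 and comes back at 14. Hydrogenolysis over Pd(OH)2/C (H2, EtOH–AcOH) should cleave the benzhydrylic C–O bond together with both benzyl ethers, giving 2-{2-[2-(4-hydroxybenzyl)-3-methoxy-5-(triisopropylsilyloxy)phenyl]ethyl}phenol F8. TBAF/AcOH in THF then releases the target 14.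

**Further compounds**
F1 | step 5 | (3-bromo-5-methoxyphenoxy)triisopropylsilane | COc1cc(O[Si](C(C)C)(C(C)C)C(C)C)cc(Br)c1
F2 | step 5 | [2-bromo-6-methoxy-4-(triisopropylsilyloxy)phenyl]lithium | COc1cc(O[Si](C(C)C)(C(C)C)C(C)C)cc(Br)c1[Li]
F3 | step 5 | [4-(benzyloxy)phenyl][2-bromo-6-methoxy-4-(triisopropylsilyloxy)phenyl]methanol | COc1cc(O[Si](C(C)C)(C(C)C)C(C)C)cc(Br)c1C(O)c1ccc(OCc2ccccc2)cc1
F4 | step 5 | {4-[4-(benzyloxy)benzyl]-3-bromo-5-methoxyphenoxy}triisopropylsilane | COc1cc(O[Si](C(C)C)(C(C)C)C(C)C)cc(Br)c1Cc1ccc(OCc2ccccc2)cc1
F5 | step 5 | [2-(2-benzyloxyphenyl)ethyl]zinc bromide | Br[Zn]CCc1ccccc1OCc1ccccc1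
F6 | step 4 | 1-(benzyloxy)-2-(2-iodoethyl)benzene | ICCc1ccccc1OCc1ccccc1
F7 | step 4 | [2-(2-benzyloxyphenyl)ethyl]lithium | [Li]CCc1ccccc1OCc1ccccc1
F8 | step 6 | 2-{2-[2-(4-hydroxybenzyl)-3-methoxy-5-(triisopropylsilyloxy)phenyl]ethyl}phenol | COc1cc(O[Si](C(C)C)(C(C)C)C(C)C)cc(CCc2ccccc2O)c1Cc1ccc(O)cc1
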